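The 1,2-dioxane is disconnected at C3–O and C3–C4 (C1 = ester carbon). The O–O–C6–C5=C4 unit of a tertiary allylic hydroperoxide is the peroxide counterpart of a homoallylic alcohol, so condensation with an aldehyde that supplies C3, followed by vinylsilane-terminated peroxycarbenium cyclisation under a confined chiral Brønsted acid, builds the ring, its C4=C5 alkene and the C3 stereocentre in one operation. The precursor is the (R)-configured tertiary hydroperoxide bearing a (Z)-2-(trimethylsilyl)vinyl group and the trimethylcyclohexenone side chain, made by invertive perhydrolysis of an enantioenriched terminal epoxide; its partner is the silyl-protected (S)-α-methyl aldehyde that brings C1 and C2.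

Key step: step 12

Remark and assumption on the chemistry: atoms are numbered along the target chain (C1 ester carbon, C2 its α-carbon, C3 and C6 the dioxane carbons on oxygen, C4 and C5 between them); dihydro-β-ionone has no ring carbonyl, so the enone is installed first; the (S)-BINOL form of LaLi3(binaphthoxide)3 is assumed to give the (S)-epoxide, and the (R)-BINOL form is used instead if a first run shows the opposite sense.

Step 1
Reactants: 1 dihydro-β-ionone [4-(2,6,6-trimethylcyclohex-1-en-1-yl)butan-2-one]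
Product: 2 2,4,4-trimethyl-3-(3-oxobutyl)cyclohex-2-en-1-one
Conditions: t-BuOOH (70% aq.), Rh2(caprolactamate)4 (1 mol %), K2CO3, CH2Cl2, rt
Reagents that add atoms: tert-butyl hydroperoxide, CC(C)(C)OO
Why: Radical allylic C–H oxidation by tert-butylperoxyl radicals should convert the only ring methylene next to the tetrasubstituted alkene into the enone carbonyl, the exocyclic allylic CH2 being shielded by the gem-dimethyl group and the methyl ketone being inert, and no stereocentre is formed.

Step 2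
Reactants: 2 2,4,4-trimethyl-3-(3-oxobutyl)cyclohex-2-en-1-one
Product: 3 2,4,4-trimethyl-3-{2-[(2S)-2-methyloxiran-2-yl]ethyl}cyclohex-2-en-1-one
Conditions: Me3S(O)I, NaH, THF, rt; then 2, (S)-LaLi3(binaphthoxide)3 (5 mol %), [2,4,6-(MeO)3C6H2]3P=O (5 mol %), 5 Å MS, THF, rt
Reagents that add atoms: dimethylsulfoxonium methylide (from trimethylsulfoxonium iodide and NaH), C[S+](C)(=O)[CH2-]
Why: Catalytic asymmetric Corey–Chaykovsky epoxidation of a methyl ketone, in which the lanthanum–lithium binaphthoxide binds ketone and ylide and delivers CH2 to one carbonyl face, should set the quaternary centre as (S) by catalyst control, while the hindered conjugated ring ketone with its fully substituted β-carbon should neither epoxidise nor cyclopropanate.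

Step 3
Reactants: 3 2,4,4-trimethyl-3-{2-[(2S)-2-methyloxiran-2-yl]ethyl}cyclohex-2-en-1-one
Product: 4 3-[(3R)-3-hydroperoxy-4-hydroxy-3-methylbutyl]-2,4,4-trimethylcyclohex-2-en-1-one
Conditions: H2O2 (anhydrous, in Et2O, excess), H3PMo12O40 (cat.), Et2O, rt
Reagents that add atoms: hydrogen peroxide, OO
Why: Acid-catalysed perhydrolysis of a 2,2-disubstituted epoxide breaks the C–O bond at the more substituted carbon by backside attack in a borderline SN2 process, so the (S)-epoxide should give the (R)-tertiary hydroperoxide by inversion, and the hindered conjugated ketone should resist peroxyketal formation.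

Step 4
Reactants: 4 3-[(3R)-3-hydroperoxy-4-hydroxy-3-methylbutyl]-2,4,4-trimethylcyclohex-2-en-1-one
Product: 5 3-[(3R)-3-{[tert-butyl(dimethyl)silyl]peroxy}-4-hydroxy-3-methylbutyl]-2,4,4-trimethylcyclohex-2-en-1-one
Conditions: TBSCl (1.05 equiv), imidazole, CH2Cl2, −20 °C
Reagents that add atoms: tert-butyl(chloro)dimethylsilane, CC(C)(C)[Si](C)(C)Cl
Why: Chemoselective O-silylation should mask the hydroperoxide as a chromatography-stable silyl peroxide, because the more acidic, α-effect-activated OOH reacts faster than the neopentyl-type primary alcohol, and the stereocentre is not touched.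

Step 5
Reactants: 5 3-[(3R)-3-{[tert-butyl(dimethyl)silyl]peroxy}-4-hydroxy-3-methylbutyl]-2,4,4-trimethylcyclohex-2-en-1-one
Product: 6 (2R)-2-{[tert-butyl(dimethyl)silyl]peroxy}-2-methyl-4-(2,6,6-trimethyl-3-oxocyclohex-1-en-1-yl)butanal
Conditions: Dess–Martin periodinane, CH2Cl2, 0 °C to rt
Reagents that add atoms: none
Why: Dess–Martin oxidation of the primary alcohol is neutral and peroxide-tolerant and should give an α-quaternary aldehyde that cannot enolise, so the peroxide-bearing centre stays intact.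

Step 6
Reactants: 6 (2R)-2-{[tert-butyl(dimethyl)silyl]peroxy}-2-methyl-4-(2,6,6-trimethyl-3-oxocyclohex-1-en-1-yl)butanal
Product: 7 3-[(3R)-3-{[tert-butyl(dimethyl)silyl]peroxy}-3-methylpent-4-yn-1-yl]-2,4,4-trimethylcyclohex-2-en-1-one
Conditions: MeC(O)C(N2)P(O)(OMe)2, K2CO3, MeOH, 0 °C to rt
Reagents that add atoms: dimethyl (1-diazo-2-oxopropyl)phosphonate, COP(=O)(OC)C(=[N+]=[N-])C(C)=O
Why: Ohira–Bestmann (Seyferth–Gilbert) homologation should turn the aldehyde into the terminal alkyne through a diazoalkene and a 1,2-shift of the alkylidene carbene, under carbonate in methanol at low temperature, which the hindered ketone and the bulky silyl peroxide should survive.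

Step 7
Reactants: 7 3-[(3R)-3-{[tert-butyl(dimethyl)silyl]peroxy}-3-methylpent-4-yn-1-yl]-2,4,4-trimethylcyclohex-2-en-1-one
Product: 9 3-[(3R)-3-{[tert-butyl(dimethyl)silyl]peroxy}-3-methyl-5-(trimethylsilyl)pent-4-yn-1-yl]-2,4,4-trimethylcyclohex-2-en-1-one, via silyl dienol ether 8 (not isolated)
Conditions: LiN(SiMe3)2 (2.5 equiv), Me3SiCl (3 equiv), THF, −78 °C; aq. citric acid
Reagents that add atoms: chlorotrimethylsilane, C[Si](C)(C)Cl
Why: Deprotonation of the terminal alkyne with in situ silyl trapping (alkyne C-silylation) should give the silylalkyne, and because the ring ketone is enolised and O-silylated at the same time, the transient silyl dienol ether 8 is hydrolysed back to the enone on mild acidic work-up.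

Step 8
Reactants: 9 3-[(3R)-3-{[tert-butyl(dimethyl)silyl]peroxy}-3-methyl-5-(trimethylsilyl)pent-4-yn-1-yl]-2,4,4-trimethylcyclohex-2-en-1-one
Product: 10 3-[(3R,4Z)-3-{[tert-butyl(dimethyl)silyl]peroxy}-3-methyl-5-(trimethylsilyl)pent-4-en-1-yl]-2,4,4-trimethylcyclohex-2-en-1-one
Conditions: KO2CN=NCO2K, AcOH, MeOH/CH2Cl2, 0 °C to rt
Reagents that add atoms: none
Why: Diimide reduction delivers two hydrogens to the same face of the alkyne in a concerted step and so should give the (Z)-vinylsilane, while the O–O bond and the tetrasubstituted enone alkene are inert and the hindered cis-alkene formed is slow to reduce further.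

Step 9
Reactants: 10 3-[(3R,4Z)-3-{[tert-butyl(dimethyl)silyl]peroxy}-3-methyl-5-(trimethylsilyl)pent-4-en-1-yl]-2,4,4-trimethylcyclohex-2-en-1-one
Product: 11 3-[(3R,4Z)-3-hydroperoxy-3-methyl-5-(trimethylsilyl)pent-4-en-1-yl]-2,4,4-trimethylcyclohex-2-en-1-one
Conditions: Bu4NF, AcOH, THF, 0 °C
Reagents that add atoms: none
Why: Buffered fluoride desilylation should cleave the O–Si bond of the silyl peroxide much faster than the vinylic C–Si bond, and the tertiary hydroperoxide released has no α-hydrogen for base-induced fragmentation, although it should be used promptly.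

Step 10
Reactants: 12 methyl (2S)-3-hydroxy-2-methylpropanoate
Product: 13 methyl (2S)-3-{[tert-butyl(dimethyl)silyl]oxy}-2-methylpropanoate
Conditions: TBSCl, imidazole, CH2Cl2, 0 °C to rt
Reagents that add atoms: tert-butyl(chloro)dimethylsilane, CC(C)(C)[Si](C)(C)Cl
Why: Standard silyl ether formation at the primary alcohol does not involve the stereocentre.

Step 11
Reactants: 13 methyl (2S)-3-{[tert-butyl(dimethyl)silyl]oxy}-2-methylpropanoate
Product: 14 (2S)-3-{[tert-butyl(dimethyl)silyl]oxy}-2-methylpropanal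
Conditions: i-Bu2AlH (1.05 equiv), CH2Cl2, −78 °C; aq. potassium sodium tartrate
Reagents that add atoms: none
Why: Partial hydride reduction of the ester with one equivalent of hydride at −78 °C should stop at the aldehyde oxidation level, and the configurationally labile product is used at once without chromatography so that C2 is not epimerised.

Step 12
Reactants: 11 3-[(3R,4Z)-3-hydroperoxy-3-methyl-5-(trimethylsilyl)pent-4-en-1-yl]-2,4,4-trimethylcyclohex-2-en-1-one; 14 (2S)-3-{[tert-butyl(dimethyl)silyl]oxy}-2-methylpropanal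
Product: 17 3-{2-[(3R,6R)-6-[(2S)-1-{[tert-butyl(dimethyl)silyl]oxy}propan-2-yl]-3-methyl-3,6-dihydro-1,2-dioxin-3-yl]ethyl}-2,4,4-trimethylcyclohex-2-en-1-one, via peroxyhemiacetal 15 (not isolated), via peroxycarbenium ion 16 (not isolated)
Conditions: confined chiral imidodiphosphorimidate Brønsted acid (BINOL-derived, 3,3′-diaryl, N-triflyl; 5 mol %), slow addition of 14, CH2Cl2, −40 °C
Reagents that add atoms: none
Why: Proposed new method: hydroperoxide 11 adds to aldehyde 14 to give peroxyhemiacetal 15, which the acid ionises with loss of water to the (E)-peroxycarbenium ion 16, held as an ion pair inside the chiral anion; the silicon-bearing carbon C4 attacks C3 while charge builds at C5 β to silicon, and loss of the silyl group, taken up by the water of condensation as Me3SiOH so that the proton returns to the catalyst, leaves the C4=C5 bond. The closest known reaction types are the silyl-Prins cyclisation of (Z)-vinylsilyl homoallylic alcohols with aldehydes to dihydropyrans, the Lewis-acid allylation of peroxycarbenium ions by allylsilanes and imidodiphosphorimidate-catalysed asymmetric Prins cyclisations of aliphatic aldehydes. The 3,6-dihydro-1,2-dioxine ring closes in a chair-like 6-endo-trig mode with the alkene inside the ring; the (Z) geometry holds the C–Si bond pseudo-axial and parallel to the emptying orbital at C5, so attack through C4 wins over 5-exo attack through C5, which would place charge α to silicon and next to the peroxide. C3 is the only new stereocentre and is set by the face of the peroxycarbenium carbon that C4 reaches: the target needs the chair with the C3 substituent and the C6 methyl equatorial and the C6 chain axial, which the substrate does not favour (methyl and chain at C6 are nearly equal in size and the Felkin–Anh preference from C2 points weakly to the C3 epimer), so the confined counteranion must impose it and both catalyst antipodes are to be screened. The step also needs chemoselectivity for ionisation of the hemiacetal C–OH over heterolysis or Hock rearrangement of the tertiary allylic C–OO bond and over enolisation of 14 at C2, which a confined acid, low temperature and a low stationary concentration of 14 are meant to secure; C2 and C6 are carried through unchanged.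

Step 13
Reactants: 17 3-{2-[(3R,6R)-6-[(2S)-1-{[tert-butyl(dimethyl)silyl]oxy}propan-2-yl]-3-methyl-3,6-dihydro-1,2-dioxin-3-yl]ethyl}-2,4,4-trimethylcyclohex-2-en-1-one
Product: 18 3-{2-[(3R,6R)-6-[(2S)-1-{[tert-butyl(dimethyl)silyl]oxy}propan-2-yl]-3-methyl-1,2-dioxan-3-yl]ethyl}-2,4,4-trimethylcyclohex-2-en-1-one
Conditions: KO2CN=NCO2K, AcOH, MeOH/CH2Cl2, 0 °C to rt
Reagents that add atoms: none
Why: Diimide reduction should saturate the cis-disubstituted ring alkene without cleaving the O–O bond, as is usual for 3,6-dihydro-1,2-dioxines, and leaves the tetrasubstituted enone alkene and all three stereocentres untouched.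

Step 14
Reactants: 18 3-{2-[(3R,6R)-6-[(2S)-1-{[tert-butyl(dimethyl)silyl]oxy}propan-2-yl]-3-methyl-1,2-dioxan-3-yl]ethyl}-2,4,4-trimethylcyclohex-2-en-1-one
Product: 19 3-{2-[(3R,6R)-6-[(2S)-1-hydroxypropan-2-yl]-3-methyl-1,2-dioxan-3-yl]ethyl}-2,4,4-trimethylcyclohex-2-en-1-one
Conditions: HF·pyridine, THF, 0 °C
Reagents that add atoms: none
Why: Cleavage of the primary silyl ether by HF under mildly acidic conditions avoids the base that could trigger Kornblum–DeLaMare fragmentation at the C3–H of the dioxane.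

Step 15
Reactants: 19 3-{2-[(3R,6R)-6-[(2S)-1-hydroxypropan-2-yl]-3-methyl-1,2-dioxan-3-yl]ethyl}-2,4,4-trimethylcyclohex-2-en-1-one
Product: 21 (2R)-2-{(3R,6R)-6-methyl-6-[2-(2,6,6-trimethyl-3-oxocyclohex-1-en-1-yl)ethyl]-1,2-dioxan-3-yl}propanoic acid, via aldehyde 20 (not isolated)
Conditions: TEMPO (cat.), PhI(OAc)2, MeCN/H2O, rt
Reagents that add atoms: water, O
Why: Oxoammonium-mediated oxidation takes the primary alcohol through the hydrate of aldehyde 20 to the acid under near-neutral conditions, so neither epimerisation at C2 nor β-elimination of the peroxide should occur.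

Step 16
Reactants: 21 (2R)-2-{(3R,6R)-6-methyl-6-[2-(2,6,6-trimethyl-3-oxocyclohex-1-en-1-yl)ethyl]-1,2-dioxan-3-yl}propanoic acid
Product: 22 diacarperoxide A [methyl (2R)-2-{(3R,6R)-6-methyl-6-[2-(2,6,6-trimethyl-3-oxocyclohex-1-en-1-yl)ethyl]-1,2-dioxan-3-yl}propanoate]
Conditions: Me3SiCHN2, MeOH/toluene, 0 °C
Reagents that add atoms: (trimethylsilyl)diazomethane, C[Si](C)(C)C=[N+]=[N-]
Why: Methyl ester formation by protonation of the diazoalkane and O-alkylation of the carboxylate is base-free, so the β-peroxy ester is not exposed to conditions that cause retro-oxa-Michael cleavage.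

Compound list
1 | dihydro-β-ionone, 4-(2,6,6-trimethylcyclohex-1-en-1-yl)butan-2-one | CC(=O)CCC1=C(C)CCCC1(C)C | starting material
2 | 2,4,4-trimethyl-3-(3-oxobutyl)cyclohex-2-en-1-one | CC(=O)CCC1=C(C)C(=O)CCC1(C)C | intermediate
3 | 2,4,4-trimethyl-3-{2-[(2S)-2-methyloxiran-2-yl]ethyl}cyclohex-2-en-1-one | C1O[C@@]1(C)CCC2=C(C)C(=O)CCC2(C)C | intermediate
4 | 3-[(3R)-3-hydroperoxy-4-hydroxy-3-methylbutyl]-2,4,4-trimethylcyclohex-2-en-1-one | OC[C@@](C)(CCC1=C(C)C(=O)CCC1(C)C)OO | intermediate
5 | 3-[(3R)-3-{[tert-butyl(dimethyl)silyl]peroxy}-4-hydroxy-3-methylbutyl]-2,4,4-trimethylcyclohex-2-en-1-one | OC[C@@](C)(CCC1=C(C)C(=O)CCC1(C)C)OO[Si](C)(C)C(C)(C)C | intermediate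
6 | (2R)-2-{[tert-butyl(dimethyl)silyl]peroxy}-2-methyl-4-(2,6,6-trimethyl-3-oxocyclohex-1-en-1-yl)butanal | O=C[C@@](C)(CCC1=C(C)C(=O)CCC1(C)C)OO[Si](C)(C)C(C)(C)C | intermediate
7 | 3-[(3R)-3-{[tert-butyl(dimethyl)silyl]peroxy}-3-methylpent-4-yn-1-yl]-2,4,4-trimethylcyclohex-2-en-1-one | C#C[C@@](C)(CCC1=C(C)C(=O)CCC1(C)C)OO[Si](C)(C)C(C)(C)C | intermediate
8 | tert-butyl(dimethyl)silyl (3R)-3-methyl-1-(trimethylsilyl)-5-{2,6,6-trimethyl-3-[(trimethylsilyl)oxy]cyclohexa-1,3-dien-1-yl}pent-1-yn-3-yl peroxide (silyl dienol ether, not isolated) | C[Si](C)(C)C#C[C@@](C)(CCC1=C(C)C(O[Si](C)(C)C)=CCC1(C)C)OO[Si](C)(C)C(C)(C)C | intermediate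
9 | 3-[(3R)-3-{[tert-butyl(dimethyl)silyl]peroxy}-3-methyl-5-(trimethylsilyl)pent-4-yn-1-yl]-2,4,4-trimethylcyclohex-2-en-1-one | C[Si](C)(C)C#C[C@@](C)(CCC1=C(C)C(=O)CCC1(C)C)OO[Si](C)(C)C(C)(C)C | intermediate
10 | 3-[(3R,4Z)-3-{[tert-butyl(dimethyl)silyl]peroxy}-3-methyl-5-(trimethylsilyl)pent-4-en-1-yl]-2,4,4-trimethylcyclohex-2-en-1-one | C[Si](C)(C)/C=C\[C@@](C)(CCC1=C(C)C(=O)CCC1(C)C)OO[Si](C)(C)C(C)(C)C | intermediate
11 | 3-[(3R,4Z)-3-hydroperoxy-3-methyl-5-(trimethylsilyl)pent-4-en-1-yl]-2,4,4-trimethylcyclohex-2-en-1-one | C[Si](C)(C)/C=C\[C@@](C)(CCC1=C(C)C(=O)CCC1(C)C)OO | intermediate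
12 | methyl (2S)-3-hydroxy-2-methylpropanoate | COC(=O)[C@@H](C)CO | starting material
13 | methyl (2S)-3-{[tert-butyl(dimethyl)silyl]oxy}-2-methylpropanoate | COC(=O)[C@@H](C)CO[Si](C)(C)C(C)(C)C | intermediate
14 | (2S)-3-{[tert-butyl(dimethyl)silyl]oxy}-2-methylpropanal | CC(C)(C)[Si](C)(C)OC[C@H](C)C=O | intermediate
15 | 3-[(3R,4Z)-3-({(2S)-3-{[tert-butyl(dimethyl)silyl]oxy}-1-hydroxy-2-methylpropyl}peroxy)-3-methyl-5-(trimethylsilyl)pent-4-en-1-yl]-2,4,4-trimethylcyclohex-2-en-1-one (peroxyhemiacetal, both epimers at the hemiacetal carbon, not isolated) | C[Si](C)(C)/C=C\[C@@](C)(CCC1=C(C)C(=O)CCC1(C)C)OOC(O)[C@@H](C)CO[Si](C)(C)C(C)(C)C | intermediate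
16 | (E)-peroxycarbenium ion formed from 15 by loss of water, paired with the catalyst anion (not isolated) | C[Si](C)(C)/C=C\[C@@](C)(CCC1=C(C)C(=O)CCC1(C)C)O/[O+]=C/[C@@H](C)CO[Si](C)(C)C(C)(C)C | intermediate
17 | 3-{2-[(3R,6R)-6-[(2S)-1-{[tert-butyl(dimethyl)silyl]oxy}propan-2-yl]-3-methyl-3,6-dihydro-1,2-dioxin-3-yl]ethyl}-2,4,4-trimethylcyclohex-2-en-1-one | CC(C)(C)[Si](C)(C)OC[C@H](C)[C@H]1C=C[C@@](C)(CCC2=C(C)C(=O)CCC2(C)C)OO1 | intermediate
18 | 3-{2-[(3R,6R)-6-[(2S)-1-{[tert-butyl(dimethyl)silyl]oxy}propan-2-yl]-3-methyl-1,2-dioxan-3-yl]ethyl}-2,4,4-trimethylcyclohex-2-en-1-one | CC(C)(C)[Si](C)(C)OC[C@H](C)[C@H]1CC[C@@](C)(CCC2=C(C)C(=O)CCC2(C)C)OO1 | intermediate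
19 | 3-{2-[(3R,6R)-6-[(2S)-1-hydroxypropan-2-yl]-3-methyl-1,2-dioxan-3-yl]ethyl}-2,4,4-trimethylcyclohex-2-en-1-one | OC[C@H](C)[C@H]1CC[C@@](C)(CCC2=C(C)C(=O)CCC2(C)C)OO1 | intermediate
20 | (2R)-2-{(3R,6R)-6-methyl-6-[2-(2,6,6-trimethyl-3-oxocyclohex-1-en-1-yl)ethyl]-1,2-dioxan-3-yl}propanal (not isolated) | O=C[C@H](C)[C@H]1CC[C@@](C)(CCC2=C(C)C(=O)CCC2(C)C)OO1 | intermediate
21 | (2R)-2-{(3R,6R)-6-methyl-6-[2-(2,6,6-trimethyl-3-oxocyclohex-1-en-1-yl)ethyl]-1,2-dioxan-3-yl}propanoic acid | OC(=O)[C@H](C)[C@H]1CC[C@@](C)(CCC2=C(C)C(=O)CCC2(C)C)OO1 | intermediate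
22 | diacarperoxide A, methyl (2R)-2-{(3R,6R)-6-methyl-6-[2-(2,6,6-trimethyl-3-oxocyclohex-1-en-1-yl)ethyl]-1,2-dioxan-3-yl}propanoate | COC(=O)[C@H](C)[C@H]1CC[C@@](C)(CCC2=C(C)C(=O)CCC2(C)C)OO1 | target

Total step count: 16. Longest linear sequence: 14 steps (steps 1–9 and 12–16, from dihydro-β-ionone); the aldehyde branch adds steps 10 and 11.

Steps most likely to fail

Step 12. The confined anion may not discriminate the two faces of the peroxycarbenium carbon well enough to override the weak Felkin–Anh bias from C2. The tertiary allylic C–OO bond may ionise or undergo Hock-type rearrangement before the ring closes, and the vinylsilane may be protodesilylated. The fallback uses known chemistry and makes the C2–C3 bond last, by Lewis-acid-mediated addition of a silyl ketene acetal to a cyclic peroxycarbenium ion generated from a 3-alkoxy-1,2-dioxane. It sets out from aldehyde 6. Wittig reaction with Ph3P=CHCHO in warm toluene should give (2E,4R)-4-{[tert-butyl(dimethyl)silyl]peroxy}-4-methyl-6-(2,6,6-trimethyl-3-oxocyclohex-1-en-1-yl)hex-2-enal F1. Diimide (KO2CN=NCO2K, AcOH) should saturate the conjugated alkene to (4R)-4-{[tert-butyl(dimethyl)silyl]peroxy}-4-methyl-6-(2,6,6-trimethyl-3-oxocyclohex-1-en-1-yl)hexanal F2. p-TsOH in MeOH should remove the silyl group, close the six-membered peroxyhemiacetal and convert it into 3-{2-[(3R)-6-methoxy-3-methyl-1,2-dioxan-3-yl]ethyl}-2,4,4-trimethylcyclohex-2-en-1-one F3. Me3SiOTf with (E)-1-methoxy-1-(trimethylsilyloxy)prop-1-ene in CH2Cl2 at −78 °C should then add the propanoate unit at C3. This fallback comes back to the route at 22, which would be formed together with its C2 and C3 epimers and would have to be separated by chromatography.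

Step 2. Enantiofacial control in the methylene transfer may be incomplete or of the opposite sense, and the ylide may react at the ring enone. The fallback replaces the one-carbon epoxidation by a Sharpless epoxidation of an allylic alcohol, whose facial sense is secure, followed by glycol cleavage. It sets out from 2. Horner–Wadsworth–Emmons olefination of the methyl ketone with triethyl phosphonoacetate and NaH should give, after separation of the minor Z isomer, ethyl (2E)-3-methyl-5-(2,6,6-trimethyl-3-oxocyclohex-1-en-1-yl)pent-2-enoate F4. i-Bu2AlH should reduce ester and ring ketone to (2E)-5-(3-hydroxy-2,6,6-trimethylcyclohex-1-en-1-yl)-3-methylpent-2-en-1-ol F5. Sharpless epoxidation of the primary allylic alcohol (Ti(OiPr)4, L-(+)-diethyl tartrate, t-BuOOH, 4 Å MS, CH2Cl2, −20 °C) should give {(2S,3S)-3-[2-(3-hydroxy-2,6,6-trimethylcyclohex-1-en-1-yl)ethyl]-3-methyloxiran-2-yl}methanol F6. MnO2 should reoxidise only the ring allylic alcohol to 3-{2-[(2S,3S)-3-(hydroxymethyl)-2-methyloxiran-2-yl]ethyl}-2,4,4-trimethylcyclohex-2-en-1-one F7. Perhydrolysis (H2O2, H3PMo12O40) with inversion at the tertiary carbon should give 3-[(3R,4S)-3-hydroperoxy-4,5-dihydroxy-3-methylpentyl]-2,4,4-trimethylcyclohex-2-en-1-one F8. Silylation of the hydroperoxide with one equivalent of TBSCl and imidazole at low temperature should give 3-[(3R,4S)-3-{[tert-butyl(dimethyl)silyl]peroxy}-4,5-dihydroxy-3-methylpentyl]-2,4,4-trimethylcyclohex-2-en-1-one F9. NaIO4 cleavage of the diol then comes back to the route at aldehyde 6.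

Step 8. Hydrogen transfer from diimide to the hindered silylalkyne may be too slow for full conversion, or reduction may continue past the alkene. The fallback puts silicon and the Z geometry in together by trans-hydrosilylation of the terminal alkyne. It sets out from 7. Et3SiH with [RuCl2(p-cymene)]2 in CH2Cl2 should give 3-[(3R,4Z)-3-{[tert-butyl(dimethyl)silyl]peroxy}-3-methyl-5-(triethylsilyl)pent-4-en-1-yl]-2,4,4-trimethylcyclohex-2-en-1-one F10. Bu4NF and AcOH should release 3-[(3R,4Z)-3-hydroperoxy-3-methyl-5-(triethylsilyl)pent-4-en-1-yl]-2,4,4-trimethylcyclohex-2-en-1-one F11. F11 is taken through the conditions of step 12 in place of 11; the silyl group is lost there, so the fallback comes back to the route at 17.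

Further compounds
F1 | step 12 | (2E,4R)-4-{[tert-butyl(dimethyl)silyl]peroxy}-4-methyl-6-(2,6,6-trimethyl-3-oxocyclohex-1-en-1-yl)hex-2-enal | O=C/C=C/[C@@](C)(CCC1=C(C)C(=O)CCC1(C)C)OO[Si](C)(C)C(C)(C)C
F2 | step 12 | (4R)-4-{[tert-butyl(dimethyl)silyl]peroxy}-4-methyl-6-(2,6,6-trimethyl-3-oxocyclohex-1-en-1-yl)hexanal | O=CCC[C@@](C)(CCC1=C(C)C(=O)CCC1(C)C)OO[Si](C)(C)C(C)(C)C
F3 | step 12 | 3-{2-[(3R)-6-methoxy-3-methyl-1,2-dioxan-3-yl]ethyl}-2,4,4-trimethylcyclohex-2-en-1-one (both epimers at the acetal carbon) | COC1CC[C@@](C)(CCC2=C(C)C(=O)CCC2(C)C)OO1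
F4 | step 2 | ethyl (2E)-3-methyl-5-(2,6,6-trimethyl-3-oxocyclohex-1-en-1-yl)pent-2-enoate | CCOC(=O)/C=C(\C)CCC1=C(C)C(=O)CCC1(C)C
F5 | step 2 | (2E)-5-(3-hydroxy-2,6,6-trimethylcyclohex-1-en-1-yl)-3-methylpent-2-en-1-ol (racemic at the ring carbinol) | OC/C=C(\C)CCC1=C(C)C(O)CCC1(C)C
F6 | step 2 | {(2S,3S)-3-[2-(3-hydroxy-2,6,6-trimethylcyclohex-1-en-1-yl)ethyl]-3-methyloxiran-2-yl}methanol (both epimers at the ring carbinol) | OC[C@@H]1O[C@@]1(C)CCC2=C(C)C(O)CCC2(C)C
F7 | step 2 | 3-{2-[(2S,3S)-3-(hydroxymethyl)-2-methyloxiran-2-yl]ethyl}-2,4,4-trimethylcyclohex-2-en-1-one | OC[C@@H]1O[C@@]1(C)CCC2=C(C)C(=O)CCC2(C)C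
F8 | step 2 | 3-[(3R,4S)-3-hydroperoxy-4,5-dihydroxy-3-methylpentyl]-2,4,4-trimethylcyclohex-2-en-1-one | OC[C@H](O)[C@@](C)(CCC1=C(C)C(=O)CCC1(C)C)OO
F9 | step 2 | 3-[(3R,4S)-3-{[tert-butyl(dimethyl)silyl]peroxy}-4,5-dihydroxy-3-methylpentyl]-2,4,4-trimethylcyclohex-2-en-1-one | OC[C@H](O)[C@@](C)(CCC1=C(C)C(=O)CCC1(C)C)OO[Si](C)(C)C(C)(C)C
F10 | step 8 | 3-[(3R,4Z)-3-{[tert-butyl(dimethyl)silyl]peroxy}-3-methyl-5-(triethylsilyl)pent-4-en-1-yl]-2,4,4-trimethylcyclohex-2-en-1-one | CC[Si](CC)(CC)/C=C\[C@@](C)(CCC1=C(C)C(=O)CCC1(C)C)OO[Si](C)(C)C(C)(C)C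
F11 | step 8 | 3-[(3R,4Z)-3-hydroperoxy-3-methyl-5-(triethylsilyl)pent-4-en-1-yl]-2,4,4-trimethylcyclohex-2-en-1-one | CC[Si](CC)(CC)/C=C\[C@@](C)(CCC1=C(C)C(=O)CCC1(C)C)OO
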